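## Structural features

The target 9 is (3-methylidene-2,3-dihydro-1-benzoxepin-7-yl)methyl octadecanoate. A benzene ring is fused through C5a and C9a to a seven-membered oxacycle O1–C2H2–C3(=CH2)–C4H=C5H. The exocyclic methylene on C3 and the endocyclic C4=C5 bond form a cross-conjugated 1,3-diene whose C5 end is styrenic. C7, para to the ring oxygen and meta to C5a, carries the CH2–O–CO–C17H35 side chain. There is no stereocentre, and the C4=C5 bond is cis because the ring allows nothing else. The fragile parts are the diene (acid or base can move the exocyclic bond into the ring; it can also polymerise), the allylic aryl ether at C2, and the para-alkoxybenzylic ester (ionisation under acid, saponification, hydrogenolysis). The real difficulty is closing the seven-membered ring with the 2-substituted diene already in its final, unisomerised form under neutral conditions. The key step exploits the atom pattern exocyclic CH2=C3–C4=C5: C3 and C4 are read as the two carbons of a former alkyne, and the exocyclic CH2 and C5 as the two carbons of a former vinyl group, which is the connectivity of an enyne metathesis in the endo mode.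

## Logic of the disconnections

**9 to 8.** The two double bonds C3=CH2(exocyclic) and C4=C5 are cut and re-paired as a C≡C bond (C3≡C4) and a vinyl group (C5=CH2); the C3–C4 single bond of 9 is the former triple bond. This removes the seven-membered ring and the whole diene in one isomerisation with no by-product, and leaves an acyclic ortho-disubstituted arene. In one sentence: endo-selective ring-closing enyne metathesis of the ortho-vinylaryl propargyl ether 8 gives 9 directly. The forward step must run in the endo mode (both alkyne carbons in the ring), so the metal alkylidene must enter at the alkyne and not at the styrene.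

**8 to 6 and 7.** The acyl C–O bond of the ester is cut. The ester is put on immediately before the key step so that no free hydroxyl group meets the molybdenum alkylidene, and so that the ester sees none of the earlier basic steps. The forward step must be a mild acylation that does not ionise the para-alkoxybenzylic position.

**6 to 5.** The benzylic C–H bond is cut, a change of oxidation level only. Carrying the side chain as an aldehyde through the coupling and the alkylation avoids a free para-hydroxybenzyl alcohol, which would lose hydroxide under base. The forward step must be a hydride reduction that spares the alkyne and the vinyl group.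

**5 to 3 and 4.** The O–CH2 bond of the propargyl ether is cut. This gives a phenol and a commodity three-carbon electrophile that supplies C2, C3 and C4. The forward step must be a clean O-alkylation without isomerisation of the propargyl group to an allene.

**3 to 1 and 2.** The aryl–vinyl C–C bond is cut. This leads back to a catalogue bromophenol aldehyde and a bench-stable vinyl donor that supplies C5 and the future exocyclic carbon. The forward step must be a cross-coupling that tolerates the free phenol and the aldehyde.

## Other disconnections considered

**Alternative 1:** the first idea that comes to mind. Cut O1–C2 and C4=C5. Forward: (3-formyl-4-hydroxyphenyl)methyl octadecanoate A1 is O-alkylated with 3-chloro-2-(chloromethyl)prop-1-ene to the allylic chloride A2, PPh3 gives the phosphonium salt A3, and base closes C4=C5 by intramolecular Wittig reaction. The chosen plan is preferred for three reasons. First, the ring closure of A3 runs through a strongly basic allylic ylide, which threatens the exocyclic double bond (migration into conjugation) and the ester. Second, A1 itself needs a regioselective formylation or a differentiation of two carbonyl groups. Third, the route takes at least as many steps and ends with a stoichiometric phosphine oxide, without any gain from the key step, since the four-carbon unit is simply bought whole.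

**Alternative 2:** cut C4=C5 only, as a diene–ene ring-closing metathesis. Forward: the triene [3-ethenyl-4-(2-methylidenebut-3-en-1-yloxy)phenyl]methyl octadecanoate A5, made with 2-(bromomethyl)buta-1,3-diene A4, is closed with second-generation Grubbs catalyst RuCl2(=CHPh)(PCy3)(H2IMes) with loss of ethene. The chosen plan is preferred because A4 is a volatile, polymerisable allylic bromide that is not a catalogue item and costs two extra steps from isoprene. In addition, the ruthenium carbene must distinguish the two alkenes of the diene in A5 (seven- against six-membered closure). The chosen route builds the same diene from propargyl bromide by isomerisation and loses no atoms.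

**Alternative 3:** cut O1–C2 and C4–C5 in a [4+3] annulation. Forward: base converts [4-hydroxy-3-(tosylmethyl)phenyl]methyl octadecanoate A6 into the ortho-quinone methide A7, which is trapped by the trimethylenemethane complex formed from 2-[(trimethylsilyl)methyl]allyl acetate and Pd(PPh3)4 (zerovalent palladium) to give the tetrahydrobenzoxepine A8. The chosen plan is preferred because A8 lacks the C4=C5 double bond. Introducing it needs a benzylic functionalisation at C5 and an elimination, in competition with the C2 and C4 allylic positions and the benzylic ester CH2, and with a risk of moving the exocyclic bond. That adds at least two steps of doubtful selectivity after the key step.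

Key step: step 5

Remark on the chemistry: the acyl chain is read as octadecanoyl (17 carbons beyond the carbonyl), and the target has no stereocentre.

## Route

**Step 1**
Reactants: 1 3-bromo-4-hydroxybenzaldehyde; 2 potassium vinyltrifluoroborate
Product: 3 3-ethenyl-4-hydroxybenzaldehyde
Conditions: PdCl2(dppf)·CH2Cl2 (3 mol%), Cs2CO3 (3 equiv), THF/H2O 9:1, 80 °C
Reagents that add atoms: potassium vinyltrifluoroborate, C=C[B-](F)(F)F.[K+]
Why: Suzuki–Miyaura vinylation; oxidative addition of zerovalent palladium into the C–Br bond is helped by the para-formyl group, and the slowly hydrolysing trifluoroborate keeps the concentration of the vinylboron species low, so the free phenol and the aldehyde should be tolerated.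

**Step 2**
Reactants: 3 3-ethenyl-4-hydroxybenzaldehyde; 4 propargyl bromide (3-bromoprop-1-yne)
Product: 5 3-ethenyl-4-(prop-2-yn-1-yloxy)benzaldehyde
Conditions: K2CO3 (1.5 equiv), DMF, 23 °C
Reagents that add atoms: propargyl bromide, C#CCBr
Why: Williamson ether synthesis; the phenoxide, made more acidic by the para-formyl group, should undergo clean SN2 O-alkylation with the unhindered propargylic bromide, and the weak base at room temperature should not isomerise the propargyl ether.

**Step 3**
Reactants: 5 3-ethenyl-4-(prop-2-yn-1-yloxy)benzaldehyde
Product: 6 [3-ethenyl-4-(prop-2-yn-1-yloxy)phenyl]methanol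
Conditions: NaBH4 (0.5 equiv), MeOH, 0 °C
Reagents that add atoms: none
Why: Borohydride 1,2-reduction of an aryl aldehyde; the terminal alkyne, the vinyl group and the ether are inert to NaBH4.

**Step 4**
Reactants: 6 [3-ethenyl-4-(prop-2-yn-1-yloxy)phenyl]methanol; 7 octadecanoyl chloride
Product: 8 [3-ethenyl-4-(prop-2-yn-1-yloxy)phenyl]methyl octadecanoate
Conditions: Et3N (1.5 equiv), DMAP (5 mol%), CH2Cl2, 0 to 23 °C
Reagents that add atoms: octadecanoyl chloride, ClC(=O)CCCCCCCCCCCCCCCCC
Why: DMAP-catalysed acylation of a primary benzylic alcohol by an acid chloride; the amine buffers the medium, so the para-alkoxybenzylic C–O bond should not ionise.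

**Step 5**
Reactants: 8 [3-ethenyl-4-(prop-2-yn-1-yloxy)phenyl]methyl octadecanoate
Product: 9 (3-methylidene-2,3-dihydro-1-benzoxepin-7-yl)methyl octadecanoate
Conditions: Mo(N-2,6-iPr2C6H3)(CHCMe2Ph)(2,5-Me2C4H2N)(O-2,6-iPr2C6H3) (5 mol%, formed from Mo(N-2,6-iPr2C6H3)(CHCMe2Ph)(2,5-Me2C4H2N)2 and 2,6-iPr2C6H3OH), C6H6, 0.01 M, 22 °C, N2
Reagents that add atoms: none
Why: Endo-selective ring-closing enyne metathesis, the known behaviour of stereogenic-at-molybdenum monoalkoxide and monoaryloxide pyrrolide alkylidenes with terminal-alkyne 1,6- and 1,7-enynes; 8 is a 1,7-enyne held cis on an arene. The electrophilic hexavalent molybdenum alkylidene (after the first turnover Mo=CH2) should add across the terminal alkyne before the styrene, with Mo on the unsubstituted alkyne carbon and the aryloxymethyl group on Cβ of the molybdacyclobutene, away from the bulky imido and aryloxide ligands. Ring opening of that metallacycle gives the alkylidene Mo=CH–C(=CH2)–CH2OAr, in which the exocyclic C3=CH2 bond is already in place. This alkylidene then meets the ortho-vinyl group in a [2+2]/retro-[2+2] sequence that forms C4=C5, closes the seven-membered ring (both former alkyne carbons in the ring, endo mode) and returns Mo=CH2 as the chain carrier. The net change is an isomerisation in which the terminal CH2 of the vinyl group is transferred to C3 and nothing is lost. No stereocentre is created, and the new ring alkene can only be cis. The selectivity needed is endo against exo closure (the exo mode would give a six-membered ring with a pendant vinyl group); it is secured by the alkyne-first pathway and the sterically controlled regiochemistry of alkyne insertion at molybdenum, while high dilution suppresses alkyne oligomerisation. The ester, the aryl ether and the arene are inert to this catalyst at room temperature, and the neutral conditions leave the exocyclic double bond where it is formed.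

## Compound list

1 | 3-bromo-4-hydroxybenzaldehyde | O=Cc1ccc(O)c(Br)c1 | starting material
2 | potassium vinyltrifluoroborate | C=C[B-](F)(F)F.[K+] | starting material
3 | 3-ethenyl-4-hydroxybenzaldehyde | C=Cc1cc(C=O)ccc1O | intermediate
4 | propargyl bromide (3-bromoprop-1-yne) | C#CCBr | starting material
5 | 3-ethenyl-4-(prop-2-yn-1-yloxy)benzaldehyde | C=Cc1cc(C=O)ccc1OCC#C | intermediate
6 | [3-ethenyl-4-(prop-2-yn-1-yloxy)phenyl]methanol | C=Cc1cc(CO)ccc1OCC#C | intermediate
7 | octadecanoyl chloride | ClC(=O)CCCCCCCCCCCCCCCCC | starting material
8 | [3-ethenyl-4-(prop-2-yn-1-yloxy)phenyl]methyl octadecanoate | C=Cc1cc(COC(=O)CCCCCCCCCCCCCCCCC)ccc1OCC#C | intermediate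
9 | (3-methylidene-2,3-dihydro-1-benzoxepin-7-yl)methyl octadecanoate | C=C1C=Cc2cc(COC(=O)CCCCCCCCCCCCCCCCC)ccc2OC1 | target

## Step count and risk

Total step count: 5. Longest linear sequence: 5 steps (1 to 9).

**Step 5 (key step).** The most likely failure is entry of the alkylidene at the styrene instead of the alkyne, followed by closure in the exo mode to a six-membered ring. Oligomerisation of the terminal alkyne at the metal is a second risk. Both follow from the fact that the endo outcome depends on the order and regiochemistry of two competing [2+2] events. Fallback with known chemistry, setting out from 3 and returning at 9: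
- 3 is O-alkylated with 2-(bromomethyl)buta-1,3-diene A4 (the reagent of Alternative 2, available in two steps from isoprene) using K2CO3 in DMF, to give 3-ethenyl-4-[(2-methylidenebut-3-en-1-yl)oxy]benzaldehyde F1.
- Diene–ene ring-closing metathesis of F1 with second-generation Grubbs catalyst RuCl2(=CHPh)(PCy3)(H2IMes) in CH2Cl2 at 40 °C should join the styrene to the monosubstituted end of the diene with loss of ethene, to give 3-methylidene-2,3-dihydro-1-benzoxepine-7-carbaldehyde F2.
- NaBH4 in MeOH at 0 °C gives (3-methylidene-2,3-dihydro-1-benzoxepin-7-yl)methanol F3.
- Acylation of F3 with 7 (Et3N, DMAP, CH2Cl2) gives 9.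

**Step 1.** The most likely failure is slow oxidative addition into the electron-rich bromophenoxide, together with protodeboronation of the vinyl donor and palladium-mediated oligomerisation of the vinylphenol as it forms. Fallback, setting out from 1 and returning at 5: 1 is first alkylated with 4 (K2CO3, DMF) to give 3-bromo-4-(prop-2-yn-1-yloxy)benzaldehyde F4. The ether F4 is then vinylated by Stille coupling with tributyl(vinyl)stannane (Pd(PPh3)4, toluene, 100 °C) to give 5, so the coupling is done on an aryl ether and not on a phenoxide.

**Step 2.** The most likely failure is base-induced isomerisation of the propargyl ether to the allenyl ether, or polymerisation of the ortho-vinylphenoxide during a slow alkylation. Fallback, setting out from 3 and returning at 5: Mitsunobu etherification of 3 with prop-2-yn-1-ol (PPh3, diisopropyl azodicarboxylate, THF, 0 °C), which activates the alcohol under neutral conditions and avoids the phenoxide; this fallback makes no new compound (F0).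

**Step 4.** The most likely failure is ionisation of the para-alkoxybenzylic C–O bond by the amine hydrochloride, with chloride substitution at the benzylic carbon. Fallback, setting out from 6 and returning at 8: Mitsunobu esterification of 6 with octadecanoic acid (PPh3, diisopropyl azodicarboxylate, THF, 0 °C), which forms the ester by carboxylate attack on the activated alcohol and not by acyl transfer; this fallback makes no new compound (F0).

## Further compounds

F1 | step 5 | 3-ethenyl-4-[(2-methylidenebut-3-en-1-yl)oxy]benzaldehyde | C=CC(=C)COc1ccc(C=O)cc1C=C
F2 | step 5 | 3-methylidene-2,3-dihydro-1-benzoxepine-7-carbaldehyde | C=C1C=Cc2cc(C=O)ccc2OC1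
F3 | step 5 | (3-methylidene-2,3-dihydro-1-benzoxepin-7-yl)methanol | C=C1C=Cc2cc(CO)ccc2OC1
F4 | step 1 | 3-bromo-4-(prop-2-yn-1-yloxy)benzaldehyde | O=Cc1ccc(OCC#C)c(Br)c1
F0 | step 2 | none | none
F0 | step 4 | none | none
A1 | alternative 1 | (3-formyl-4-hydroxyphenyl)methyl octadecanoate | O=Cc1cc(COC(=O)CCCCCCCCCCCCCCCCC)ccc1O
A2 | alternative 1 | [4-{[2-(chloromethyl)prop-2-en-1-yl]oxy}-3-formylphenyl]methyl octadecanoate | C=C(CCl)COc1ccc(COC(=O)CCCCCCCCCCCCCCCCC)cc1C=O
A3 | alternative 1 | {2-[(2-formyl-4-{[(octadecanoyl)oxy]methyl}phenoxy)methyl]prop-2-en-1-yl}triphenylphosphonium chloride | C=C(COc1ccc(COC(=O)CCCCCCCCCCCCCCCCC)cc1C=O)C[P+](c1ccccc1)(c1ccccc1)c1ccccc1.[Cl-]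
A4 | alternative 2 | 2-(bromomethyl)buta-1,3-diene | C=CC(=C)CBr
A5 | alternative 2 | [3-ethenyl-4-(2-methylidenebut-3-en-1-yloxy)phenyl]methyl octadecanoate | C=CC(=C)COc1ccc(COC(=O)CCCCCCCCCCCCCCCCC)cc1C=C
A6 | alternative 3 | [4-hydroxy-3-(tosylmethyl)phenyl]methyl octadecanoate | Cc1ccc(cc1)S(=O)(=O)Cc1cc(COC(=O)CCCCCCCCCCCCCCCCC)ccc1O
A7 | alternative 3 | (3-methylidene-4-oxocyclohexa-1,5-dien-1-yl)methyl octadecanoate (ortho-quinone methide) | C=C1C=C(COC(=O)CCCCCCCCCCCCCCCCC)C=CC1=O
A8 | alternative 3 | (3-methylidene-2,3,4,5-tetrahydro-1-benzoxepin-7-yl)methyl octadecanoate | C=C1CCc2cc(COC(=O)CCCCCCCCCCCCCCCCC)ccc2OC1
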